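Assumption: the SMILES is read as (1S,2R,5R,6R)-2,6-bis(4-hydroxy-3-methoxyphenyl)-3,7-dioxabicyclo[3.3.0]octan-1-ol (C2 aryl exo and cis to the OH, C6 aryl endo); these atom labels (C1, C2, O3, C4, C5, C6, O7, C8) are used for all intermediates, and "Ar" in names means 3-methoxy-4-(triisopropylsilyloxy)phenyl.

**Retrosynthetic overview**
1. Target 21 ← bis-silyl ether 20 ← 8-oxo lactone 18 (lactone to cyclic ether, then phenol deprotection).
2. 18 ← ring contraction of the benzylidene-type acetal lactone 16: the acetal carbon shifts from O to C1 of the lactone enolate, forming C1–C2, the tertiary alcohol and ring A last (ring B is made first, as the lactone).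
3. 16 ← all-cis lactone diol 14 + aldehyde 7; 14 ← cis-hydrogenation of the enol lactone 13 (sets C5 from C6).
4. 13 ← α-methylene lactone 10 (ozonolysis, hydroxymethylation) ← asymmetric 2-(methoxycarbonyl)allylation of 7 with 8 (sets C6).
5. 7 ← vanillin 6 ← guaiacol 2 + glyoxylic acid 3 ← catechol 1.

**Route**

Step 1
Reactants: 1 catechol
Product: 2 guaiacol
Conditions: MeI (1.0 equiv), Li2CO3 (1.0 equiv), DMF, 55 °C
Reagents that add atoms: iodomethane, CI
Why: Williamson O-methylation of the mono-phenoxide; the weak base and one equivalent of MeI keep it at the mono-ether.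

Step 2
Reactants: 2 guaiacol, 3 glyoxylic acid
Product: 6 vanillin, via vanillylmandelic acid 4 (not isolated), via 4-hydroxy-3-methoxyphenylglyoxylic acid 5 (not isolated)
Conditions: NaOH, H2O, 30 °C; then CuSO4 (cat.), air, 95 °C; then H2SO4 to pH 3, 60 °C
Reagents that add atoms: none
Why: para-selective hydroxyalkylation of the phenoxide (electrophilic aromatic substitution), copper-catalysed aerobic oxidation to the aryl glyoxylic acid and acid decarboxylation, i.e. the industrial vanillin sequence run without isolating the acids.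

Step 3
Reactants: 6 vanillin
Product: 7 3-methoxy-4-(triisopropylsilyloxy)benzaldehyde
Conditions: iPr3SiCl, imidazole, DMF, rt
Reagents that add atoms: chlorotriisopropylsilane, CC(C)[Si](Cl)(C(C)C)C(C)C
Why: phenol silylation; the aryl silyl ether survives amine bases, hydrogenation, amide bases and hydride, and leaves with fluoride at the end.

Step 4
Reactants: 7 3-methoxy-4-(triisopropylsilyloxy)benzaldehyde, 8 methyl 2-(bromomethyl)acrylate
Product: 10 (5R)-5-Ar-3-methylenedihydrofuran-2(3H)-one, via hydroxy ester 9 (not isolated)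
Conditions: CrCl2 (10 mol %), Nakada-type carbazole-bis(oxazoline) ligand (12 mol %, the enantiomer that gives the R carbinol), Mn powder (2 equiv), Me3SiCl, iPr2NEt (30 mol %), THF, rt; then TsOH·H2O (cat.), CH2Cl2, rt
Reagents that add atoms: none
Why: catalytic asymmetric Nozaki–Hiyama–Kishi 2-(alkoxycarbonyl)allylation, which tolerates electron-rich aryl aldehydes; the ligand-bound allylchromium adds to one aldehyde face to set C6 (R), and acid closes the γ-lactone.

Step 5
Reactants: 10 (5R)-5-Ar-3-methylenedihydrofuran-2(3H)-one, 11 formaldehyde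
Product: 13 (5S)-3-hydroxy-4-(hydroxymethyl)-5-Ar-furan-2(5H)-one, via isotetronic acid 12 (not isolated)
Conditions: O3, CH2Cl2/MeOH, −78 °C (indicator end point); Me2S, −78 to 0 °C; then 37% aq. CH2O (1.2 equiv), Et3N (0.2 equiv), THF, 0 °C
Reagents that add atoms: ozone, [O-][O+]=O
Why: ozonolysis of the exocyclic alkene gives the α-keto lactone, which sits as its enol 12; amine-catalysed aldol addition to formaldehyde at the nucleophilic enol carbon C5 installs C4 without touching C6 (the descriptor changes only through CIP priorities).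

Step 6
Reactants: 13 (5S)-3-hydroxy-4-(hydroxymethyl)-5-Ar-furan-2(5H)-one
Product: 14 (3R,4S,5R)-3-hydroxy-4-(hydroxymethyl)-5-Ar-dihydrofuran-2(3H)-one (all-cis)
Conditions: H2 (30 bar), 5% Rh/Al2O3, EtOAc, rt
Reagents that add atoms: none
Why: heterogeneous syn-hydrogenation of the enol C1=C5 bond from the face opposite the C6 aryl sets C5 (CH2OH cis to aryl, the later endo relationship) and C1 together; Rh on alumina is chosen to avoid benzylic C–O hydrogenolysis.

Step 7
Reactants: 14 all-cis lactone diol, 7 3-methoxy-4-(triisopropylsilyloxy)benzaldehyde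
Product: 16 (2S,4aR,5R,7aR)-2,5-di-Ar-tetrahydro-4H-furo[3,4-d][1,3]dioxin-7(4aH)-one, via dimethyl acetal 15 (not isolated)
Conditions: 7, HC(OMe)3, camphorsulfonic acid (cat.), MeOH, rt, concentrate; then 14, camphorsulfonic acid (5 mol %), 4 Å sieves, CH2Cl2, rt, 12 h
Reagents that add atoms: none
Why: transacetalisation to the six-membered benzylidene-type acetal under thermodynamic control; the all-cis lactone holds C4 pseudo-axial, so the dioxane chair has C5–C6 equatorial and the equatorial aryl at the acetal carbon corresponds to 2S.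

Step 8
Reactants: 16 cis-fused acetal lactone
Product: 18 (1R,4R,5R,8R)-1-hydroxy-4,8-di-Ar-3,7-dioxabicyclo[3.3.0]octan-2-one (the 8-oxo derivative of 20 in target labels), via potassium lactone enolate 17 (not isolated)
Conditions: KN(SiMe3)2 (1.1 equiv), 18-crown-6, THF, −78 °C; warm to 0 °C; AcOH, −78 °C
Reagents that add atoms: none
Why: Proposed new method: a ring-contracting [1,2]-Wittig-type O-to-C shift of an acetal carbon on a lactone enolate (1,3-dioxane to 3-hydroxytetrahydrofuran) – in the α-alkoxy enolate 17 the O–C2 bond breaks to a captodatively stabilised ketyl-type radical anion of the α-oxo lactone and a benzylic α-alkoxy radical held by the O3–C4 tether, and recombination at C1 on the only reachable face (that of C4) gives the more stable tertiary alkoxide, so ring A closes cis-fused with OH cis to H-5, while retention at the migrating carbon places the new aryl exo and cis to OH; the closest known chemistry is the retentive [1,2]-Wittig rearrangement of acetals (O-glycoside to C-glycoside) and ring-contracting Wittig rearrangements of cyclic ethers, neither shown on an enolate or for a dioxane-to-tetrahydrofuran contraction.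

Step 9
Reactants: 18 hydroxy lactone
Product: 20 (1S,2R,5R,6R)-2,6-di-Ar-3,7-dioxabicyclo[3.3.0]octan-1-ol, via lactol 19 (not isolated)
Conditions: iBu2AlH (2.5 equiv), CH2Cl2, −78 °C; aq. KNaC4H4O6; then Et3SiH (5 equiv), BF3·OEt2, CH2Cl2, −78 to −40 °C
Reagents that add atoms: none
Why: lactone to lactol, then ionic hydrogenation of the derived oxocarbenium ion (reductive deoxygenation, precedented on furofuran acetals); C8 becomes CH2 with no new stereocentre, and the low temperature keeps the benzylic ethers from ionising.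

Step 10
Reactants: 20 bis-silyl ether
Product: 21 (1S,2R,5R,6R)-2,6-bis(4-hydroxy-3-methoxyphenyl)-3,7-dioxabicyclo[3.3.0]octan-1-ol (target)
Conditions: Bu4NF (2.5 equiv), AcOH (2.5 equiv), THF, 0 °C
Reagents that add atoms: none
Why: fluoride desilylation of the two aryl silyl ethers; acetic acid buffering avoids phenoxide-driven quinone methide opening of the benzylic ethers.

**Compound list**
1 | catechol | Oc1ccccc1O | starting material
2 | guaiacol (2-methoxyphenol) | COc1ccccc1O | intermediate
3 | glyoxylic acid | O=CC(=O)O | starting material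
4 | vanillylmandelic acid (racemic) | COc1cc(C(O)C(=O)O)ccc1O | intermediate (not isolated)
5 | 4-hydroxy-3-methoxyphenylglyoxylic acid | COc1cc(C(=O)C(=O)O)ccc1O | intermediate (not isolated)
6 | vanillin | COc1cc(C=O)ccc1O | intermediate
7 | 3-methoxy-4-(triisopropylsilyloxy)benzaldehyde | COc1cc(C=O)ccc1O[Si](C(C)C)(C(C)C)C(C)C | intermediate
8 | methyl 2-(bromomethyl)acrylate | C=C(CBr)C(=O)OC | starting material
9 | methyl (4R)-4-hydroxy-2-methylidene-4-Ar-butanoate | C=C(C[C@@H](O)c1ccc(O[Si](C(C)C)(C(C)C)C(C)C)c(OC)c1)C(=O)OC | intermediate (not isolated)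
10 | (5R)-5-Ar-3-methylenedihydrofuran-2(3H)-one | O=C1O[C@@H](c2ccc(O[Si](C(C)C)(C(C)C)C(C)C)c(OC)c2)CC1=C | intermediate
11 | formaldehyde | C=O | starting material
12 | (5R)-3-hydroxy-5-Ar-furan-2(5H)-one (isotetronic acid, enol of the α-keto lactone) | O=C1O[C@@H](c2ccc(O[Si](C(C)C)(C(C)C)C(C)C)c(OC)c2)C=C1O | intermediate (not isolated)
13 | (5S)-3-hydroxy-4-(hydroxymethyl)-5-Ar-furan-2(5H)-one | O=C1O[C@@H](c2ccc(O[Si](C(C)C)(C(C)C)C(C)C)c(OC)c2)C(CO)=C1O | intermediate
14 | (3R,4S,5R)-3-hydroxy-4-(hydroxymethyl)-5-Ar-dihydrofuran-2(3H)-one (OH, CH2OH and aryl all cis) | O=C1O[C@@H](c2ccc(O[Si](C(C)C)(C(C)C)C(C)C)c(OC)c2)[C@@H](CO)[C@H]1O | intermediate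
15 | 4-(dimethoxymethyl)-2-methoxy-1-(triisopropylsilyloxy)benzene | COC(OC)c1ccc(O[Si](C(C)C)(C(C)C)C(C)C)c(OC)c1 | intermediate (not isolated)
16 | (2S,4aR,5R,7aR)-2,5-di-Ar-tetrahydro-4H-furo[3,4-d][1,3]dioxin-7(4aH)-one (cis-fused; acetal aryl equatorial) | O=C1O[C@@H](c3ccc(O[Si](C(C)C)(C(C)C)C(C)C)c(OC)c3)[C@H]2CO[C@H](c4ccc(O[Si](C(C)C)(C(C)C)C(C)C)c(OC)c4)O[C@@H]12 | intermediate
17 | potassium enolate of 16 (C1=C8–O−) | [K+].[O-]C1=C2O[C@@H](c3ccc(O[Si](C(C)C)(C(C)C)C(C)C)c(OC)c3)OC[C@@H]2[C@H](c4ccc(O[Si](C(C)C)(C(C)C)C(C)C)c(OC)c4)O1 | intermediate (not isolated)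
18 | (1R,4R,5R,8R)-1-hydroxy-4,8-di-Ar-3,7-dioxabicyclo[3.3.0]octan-2-one | COc1cc([C@H]2OC[C@@H]3[C@H](c4ccc(O[Si](C(C)C)(C(C)C)C(C)C)c(OC)c4)OC(=O)[C@]23O)ccc1O[Si](C(C)C)(C(C)C)C(C)C | intermediate
19 | lactol of 18 (C8 hemiacetal, anomer mixture) | COc1cc([C@H]2OC[C@@H]3[C@H](c4ccc(O[Si](C(C)C)(C(C)C)C(C)C)c(OC)c4)OC(O)[C@]23O)ccc1O[Si](C(C)C)(C(C)C)C(C)C | intermediate (not isolated)
20 | (1S,2R,5R,6R)-2,6-di-Ar-3,7-dioxabicyclo[3.3.0]octan-1-ol | COc1cc([C@H]2OC[C@@H]3[C@H](c4ccc(O[Si](C(C)C)(C(C)C)C(C)C)c(OC)c4)OC[C@]23O)ccc1O[Si](C(C)C)(C(C)C)C(C)C | intermediate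
21 | (1S,2R,5R,6R)-2,6-bis(4-hydroxy-3-methoxyphenyl)-3,7-dioxabicyclo[3.3.0]octan-1-ol | COc1cc([C@H]2OC[C@@H]3[C@H](c4ccc(O)c(OC)c4)OC[C@]23O)ccc1O | target

**Count and risks**
Total step count: 10. Longest linear sequence: 10 (aldehyde 7 is used twice, in steps 4 and 7).

The three steps most likely to fail:

Step 8 (the proposed ring contraction). The enolate may not rearrange below its decomposition temperature, or the aryl at C2 may not end exo; the 2S acetal configuration from step 7, on which the exo outcome rests, is argued from conformational analysis only. Fallback with known chemistry, setting out from 16 and coming back at 20: treat 16 with iBu2AlH at −78 °C and then Et3SiH/BF3·OEt2. This deoxygenates the lactol and opens the acetal reductively at the secondary oxygen (the usual regiochemistry of silane/Lewis acid openings of six-membered benzylidene acetals), giving the all-cis tetrahydrofuranol carrying a primary aryl-methyl ether F1. Dess–Martin oxidation (NaHCO3, CH2Cl2) gives the tetrahydrofuran-3-one F2. Irradiation of F2 (Pyrex-filtered Hg lamp, benzene) then effects the Norrish–Yang photocyclisation used for paulownin: hydrogen abstraction from the benzylic ether CH2 and closure of the 1,5-biradical form C1–C2 and the tertiary alcohol on the face of the tether, with the aryl exo, giving 20 directly.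

Step 6 (hydrogenation of the enol). The tetrasubstituted enol may reduce slowly, may react through its keto tautomer (losing the cis C5/C6 relationship), or may lose the allylic or benzylic C–O bond. Fallback setting out from 13 and coming back at 16: acetalise first with 15 (camphorsulfonic acid, CH2Cl2) to the enol acetal F3, in which the enol is locked as an enol ether. Hydrogenate its C=C bond anti to the C6 aryl (Rh/Al2O3 at higher pressure, or [Ir(cod)(PCy3)(py)]PF6), then equilibrate the acetal carbon with camphorsulfonic acid to reach 16.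

Step 5 (telescoped ozonolysis and hydroxymethylation). The aldol with formaldehyde may run on to the bis-adduct or the product may dehydrate, and ozone may touch the electron-rich arene. Fallback setting out from 12 (isolated after the ozonolysis, or after OsO4/NaIO4 cleavage) and coming back at 13: Vilsmeier–Haack formylation (POCl3, DMF) at the enol carbon gives the formyl isotetronic acid F4, which can take up only one carbon. NaBH4/CeCl3 (MeOH, −78 °C) then reduces the aldehyde to 13.

Further compounds
F1 | step 8 | (3R,4S,5R)-5-Ar-4-{[(3-methoxy-4-(triisopropylsilyloxy)phenyl)methoxy]methyl}tetrahydrofuran-3-ol | O[C@H]1CO[C@@H](c2ccc(O[Si](C(C)C)(C(C)C)C(C)C)c(OC)c2)[C@H]1COCc1ccc(O[Si](C(C)C)(C(C)C)C(C)C)c(OC)c1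
F2 | step 8 | (4R,5R)-5-Ar-4-{[(3-methoxy-4-(triisopropylsilyloxy)phenyl)methoxy]methyl}dihydrofuran-3(2H)-one | O=C1CO[C@@H](c2ccc(O[Si](C(C)C)(C(C)C)C(C)C)c(OC)c2)[C@H]1COCc1ccc(O[Si](C(C)C)(C(C)C)C(C)C)c(OC)c1
F3 | step 6 | (5S)-2,5-di-Ar-4H-furo[3,4-d][1,3]dioxin-7(5H)-one (both epimers at the acetal carbon) | O=C1O[C@@H](c3ccc(O[Si](C(C)C)(C(C)C)C(C)C)c(OC)c3)C2=C1OC(c1ccc(O[Si](C(C)C)(C(C)C)C(C)C)c(OC)c1)OC2
F4 | step 5 | (2S)-4-hydroxy-5-oxo-2-Ar-2,5-dihydrofuran-3-carbaldehyde | O=CC1=C(O)C(=O)O[C@H]1c1ccc(O[Si](C(C)C)(C(C)C)C(C)C)c(OC)c1
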